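Locants used throughout: ring A is C1–C5 (C1 carries OH and the CH2O group, C3 the side chain, C5 ring B). Ring B is C1'–C5' (C1' bonded to C5, C2' the carbonyl, C3'=C4', C5' the methyl-bearing carbon). The side-chain carbons are Ca (on C3, bearing a methyl), Cb, Cc, Cd and Ce (bearing two methyls and the OOH). Compound numbers are those of the steps and the compound list below.

## Analysis of the target

The target 31 consists of two five-membered rings joined by the single bond C5–C1': ring A, a cyclopentane, and ring B, a cyclopent-2-enone. Ring A carries a tertiary hydroxyl and an acetoxymethyl group at C1, an (E,E)-dienyl chain ending in a tertiary allylic hydroperoxide at C3, and ring B at C5. The five stereocentres C1, C3, C5, C1' and C5' have the configuration 1R, 3S, 5S, 1'S, 5'R. The C1 oxygen is trans to ring B, the C3 chain is cis to ring B, and on ring B the ring A substituent at C1' is cis to the C5' methyl. This cis arrangement is the less stable one and C1' is α to the ketone, so ring B has to be formed late and kept away from strong acid or base. The hydroperoxide, the conjugated diene and a primary acetate beside a free tertiary alcohol restrict the last steps further. The main difficulties are the fully substituted carbinol C1 next to the stereocentre C5, and the relay of configuration across the ring–ring bond to C1' and C5'. The strategy rests on the bond C1–C5 of ring A: a tertiary alcohol carbon bonded to a carbon that bears a two-carbon carbonyl arm, with the oxygen trans to that arm and the C3 substituent cis to it. This is the pattern left by a ketyl radical that adds to the β-carbon of an enoate, so ring A can be opened there to an acyclic keto enoate with one stereocentre.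

## Retrosynthetic reasoning

31 ⇒ 30. The Ce–OOH bond is cut last. A photosensitised oxygen ene reaction on the skipped diene 30 places oxygen on Ce and moves the Cd=Ce double bond to Cc=Cd. The hydroperoxide therefore never has to survive any other reagent. The forward step must choose the terminal alkene and the hydrogen on Cc.

30 ⇒ 29 ⇒ 28. The acetate is put on the primary hydroxyl of diol 29, and 29 comes from the p-methoxybenzyl ether 28 by oxidative cleavage. The benzyl-type ether is kept until ring B exists for two reasons. While the C5 arm is an ester or an acid, a free cis CH2OH would lactonise onto it. A free 1,2-diol would also not survive the periodate step used earlier.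

28 ⇒ 27. Ring B is opened at C3'=C4' by a ring-closing metathesis transform. The dienone 27 has both alkenes in place, and a metathesis catalyst is neutral, which suits the epimerisable C1'.

27 ⇒ 26 ⇒ 25. The C2'–C3' bond is cut between an acyl donor and a vinyl nucleophile. The N-methoxy-N-methylamide 26 of acid 25 stops the addition at the ketone.

25 ⇒ 22 ⇒ 19 + 21. The bond C1'–C5' is cut by an ester enolate [3,3] rearrangement. Both new stereocentres then come from one chair: C5' from the carbinol centre and the (E)-alkene of the allylic alcohol 21, and C1' from the enolate geometry. Alcohol 21 is obtained from racemate 20 by resolution. This is preferred to an alkylation because no acyclic stereocontrol next to the hindered C5 has to be trusted. The propenyl group that results is lost as a small alkene in the metathesis.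

19 ⇐ 18 ⇒ 15 + 16. The side chain is cut at Ca–CH3 and Cb–Cc. A syn methyl-metalation of the terminal alkyne 15 followed by allylation with prenyl bromide 16 gives the (E)-trisubstituted alkene and the skipped diene in one flask. This has to precede the rearrangement, because the alkyne C–H would not survive the amide base.

15 ⇒ 14 ⇒ 12. The alkyne comes from aldehyde 14 by one-carbon homologation, and 14 from the vinyl group of 12 by oxidative cleavage. A vinyl group is carried at C3 rather than a 1,1-disubstituted alkene because an aldehyde is converted to the alkyne under carbonate conditions that leave the methyl ester alone, whereas a methyl ketone would need two rounds of amide base.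

12 ⇒ 11 (key disconnection). Ring A is opened at C1–C5. Forward, a ketyl generated at C1 of keto enoate 11 adds 5-exo to the enoate β-carbon. One C–C bond, the ring, and the stereocentres C1 and C5 are formed under control of C3. The ketone oxygen substituent is a p-methoxybenzyl ether because it is removable under neutral oxidative conditions at the end.

11 ⇒ 9 + 10 ⇒ 8 ⇒ 6 + 7 (from 3). The enoate is made from aldehyde 9 and the stabilised ylide 10, which does not touch the ketone. Aldehyde 9 comes from hydroxy ketone 8 by oxidation. 8 comes from a single addition of the alkoxymethyllithium 7 to lactone 6. The lactone differentiates the two arms from the start, so no protecting group is needed.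

6 ⇒ 4 + 5 and 3 ⇒ 1 + 2. The only stereocentre that must be bought with a catalyst is C3, set by an enantioselective conjugate addition of the vinyl donor 5 to the unsaturated lactone 4. Stannane 3 is an ether of alcohol 1 and the iodomethylstannane 2.

## Alternatives that were turned down

Alternative 1: The ring–ring bond C5–C1' is cut instead. Ring A would be taken from a chiral-pool cyclohexene terpene by ring contraction, and its C1=C5 alkene turned into an epoxide by a directed asymmetric epoxidation. An ester enolate hung on the C1 hydroxymethyl group would open the epoxide at C5 in a 6-exo-tet closure to give the cis-fused hydroxy lactone A1.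

- For: the opening is stereospecific, so the trans relation of the C1 oxygen and the C5 substituent follows from inversion. That is stronger than the kinetic diastereoselection of a radical closure. A1 already holds the tertiary alcohol, the CH2O carbon, C1', C5', the methyl and a vinyl group, so ring B is only a vinyl addition and a metathesis away. In step count after the key step this route is shorter than the one chosen.
- Against: a lithium ester enolate is a poor nucleophile for an epoxide. The backside line of attack on C5 has to be reached from a tether on the neighbouring carbon through a six-membered transition state fused to the cyclopentane. Base-induced opening to the allylic alkoxide, acyl transfer to the freed tertiary alkoxide and Claisen condensation compete. C1' is then set α to a lactone carbonyl under equilibrating basic conditions, with no element that ties it to C5'.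
- Comparison: the chosen route forms its ring bond by a radical addition that has no such trajectory problem, and it sets C1' and C5' together in a pericyclic step.

Alternative 2: Ring A is cut into a C3 and a C2 piece, at C1–C2 and C3–C4. A chiral phosphine adds to ethyl buta-2,3-dienoate A3, and the zwitterion combines with tert-butyl acrylate A4 to give the cyclopentene diester A2.

- For: it is catalytic, uses two commodity esters, and makes ring A in a single step with two distinguishable ester groups. On cost and on length up to the ring it is better than the chosen route.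
- Against: A2 carries only the C3 stereocentre. C1 and C5 are still the two carbons of an enoate. The tertiary alcohol and the bond to ring B would have to be added by conjugate addition and enolate oxidation, under 1,3-induction from one remote ester. The α/γ regiochemistry of the annulation and the enantioselectivity at the acrylate-derived carbon are further open points. The tert-butyl ester must also be rebuilt into the dienyl chain.
- Comparison: the chosen route forms C1 and C5 in the ring-closing event itself, with the oxygen already in place.

Alternative 3: Ring B is cut at C4'–C5'. A cross-conjugated dienone with a β-trimethylsilyl vinyl group would be closed by a Lewis acid (FeCl3) in a conrotatory 4π electrocyclisation. Loss of silicon would fix C3'=C4', and protonation of the enolate at C1' would give A5 with ring B in place.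

- For: silicon fixes the alkene position without ambiguity, the enone appears in one step instead of four, and protonation from the face away from the C5' methyl would lead to the required cis relation. On these points it is stronger than the rearrangement/metathesis sequence used here.
- Against: the sense of conrotation decides C5', and it would have to be dictated by the C5 stereocentre on the α-substituent, for which no strong bias is evident. A strong Lewis acid is applied next to a tertiary silyl ether that can ionise. The kinetically protonated cis product stays in contact with that acid.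
- Comparison: Alternative 3 does not solve ring A at all. The chosen route sets C5' by transfer from a resolved carbinol centre and C1' by enolate geometry, independent of any torquoselectivity.

Key step: step 6

Remark on the chemistry: (S)-BINAP is assigned in step 2 by analogy with the facial preference known for six-membered enones; if the sense is found reversed, (R)-BINAP is used. (E)-Pent-3-en-2-ol is taken as the commercial racemate 20 and resolved.

## Route

Step 1
Reactants: 1 (4-methoxyphenyl)methanol; 2 tributyl(iodomethyl)stannane
Product: 3 tributyl{[(4-methoxyphenyl)methoxy]methyl}stannane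
Conditions: NaH (1.2 equiv), THF/DMF, 0 °C; then 2, rt
Reagents that add atoms: none
Why: Williamson ether synthesis; the sodium alkoxide displaces iodide from the primary α-stannyl carbon.

Step 2
Reactants: 4 5,6-dihydro-2H-pyran-2-one; 5 potassium ethenyltrifluoroborate
Product: 6 (4S)-4-ethenyloxan-2-one
Conditions: [Rh(C8H12)2]BF4 (3 mol%; C8H12 = cycloocta-1,5-diene), (S)-BINAP (3.3 mol%), toluene/H2O (10:1), 100 °C; mildly acidic work-up
Reagents that add atoms: none
Why: Rhodium-catalysed asymmetric conjugate addition of an alkenylboron reagent to an α,β-unsaturated lactone (Hayashi–Miyaura type); the alkenyl–rhodium species inserts the C=C bond on the face left open by the ligand and water releases the product, which sets C3 of ring A. The acidic work-up recloses any ring-opened hydroxy acid.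

Step 3
Reactants: 6 (4S)-4-ethenyloxan-2-one; 3 tributyl{[(4-methoxyphenyl)methoxy]methyl}stannane
Product: 8 (4S)-4-ethenyl-6-hydroxy-1-[(4-methoxyphenyl)methoxy]hexan-2-one (open form; in equilibrium with its six-membered hemiketal), via [(4-methoxyphenyl)methoxy]methyllithium 7 (not isolated)
Conditions: 3 (1.3 equiv), n-BuLi (1.25 equiv), THF, −78 °C; then 6, −78 °C; NH4Cl (aq) at −78 °C
Reagents that add atoms: none
Why: Tin–lithium exchange gives the α-alkoxymethyllithium, which adds once to the δ-lactone; the tetrahedral lithium hemiketal alkoxide does not collapse at −78 °C, so a second addition is avoided, and the stereocentre is not involved.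

Step 4
Reactants: 8 (4S)-4-ethenyl-6-hydroxy-1-[(4-methoxyphenyl)methoxy]hexan-2-one
Product: 9 (3S)-3-ethenyl-6-[(4-methoxyphenyl)methoxy]-5-oxohexanal
Conditions: TEMPO (10 mol%), PhI(OAc)2 (1.2 equiv), CH2Cl2, rt
Reagents that add atoms: none
Why: Oxoammonium oxidation of a primary alcohol to the aldehyde; the hemiketal form has no carbinol hydrogen, so only the open form is consumed and the equilibrium drains without over-oxidation.

Step 5
Reactants: 9 (3S)-3-ethenyl-6-[(4-methoxyphenyl)methoxy]-5-oxohexanal; 10 methyl (triphenyl-λ5-phosphanylidene)acetate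
Product: 11 methyl (2E,5S)-5-ethenyl-8-[(4-methoxyphenyl)methoxy]-7-oxooct-2-enoate
Conditions: 10 (1.1 equiv), CH2Cl2, 0 °C → rt
Reagents that add atoms: none
Why: Wittig olefination with a stabilised ylide, which reacts with the aldehyde and not with the ketone and gives the (E)-enoate; no base is present, so the 1,5-keto aldehyde cannot undergo aldol closure.

Step 6
Reactants: 11 methyl (2E,5S)-5-ethenyl-8-[(4-methoxyphenyl)methoxy]-7-oxooct-2-enoate
Product: 12 methyl 2-[(1S,2R,4S)-4-ethenyl-2-hydroxy-2-{[(4-methoxyphenyl)methoxy]methyl}cyclopentyl]acetate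
Conditions: SmI2 (2.4 equiv, 0.1 M in THF, added over 1 h), t-BuOH (3 equiv), THF (10 mM), −78 °C
Reagents that add atoms: none
Why: One electron from divalent samarium turns the ketone of 11 into a ketyl radical anion, held in a five-membered chelate by the ether oxygen; the ketyl carbon adds to the β-carbon of the enoate and forms C1–C5, the α-ester radical takes up a second electron, and t-BuOH protonates the resulting samarium enolate. The closest known reaction type is the SmI2-mediated ketyl–olefin cyclisation of ketones onto α,β-unsaturated esters. Ring A closes in the 5-exo-trig mode through a chair-like transition state. C1 is controlled by the bulky, electron-rich O–Sm group, which turns away from the enoate, so the hydroxyl ends trans and the aryloxymethyl group cis to the new acetate arm. C5 is controlled by the existing C3 centre, whose vinyl group takes a pseudo-equatorial position in the chair and therefore ends cis to the arm. The step needs chemoselectivity against a second reduction of the ketyl with loss of the α-oxygen; ring closure is unimolecular and that reduction is bimolecular, so slow addition of SmI2 at high dilution and low temperature favours closure onto the (E)-enoate, the best radical acceptor present. Hydroxyl and ester arm lie on opposite faces, so no lactone forms and 12 is isolated as the open hydroxy ester.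

Step 7
Reactants: 12 methyl 2-[(1S,2R,4S)-4-ethenyl-2-hydroxy-2-{[(4-methoxyphenyl)methoxy]methyl}cyclopentyl]acetate
Product: 14 methyl 2-[(1S,2R,4S)-4-formyl-2-hydroxy-2-{[(4-methoxyphenyl)methoxy]methyl}cyclopentyl]acetate, via side-chain 1,2-diol 13 (not isolated)
Conditions: OsO4 (2 mol%), NaIO4 (4 equiv), 2,6-lutidine (2 equiv), 1,4-dioxane/H2O (3:1), rt
Reagents that add atoms: osmium tetroxide, O=[Os](=O)(=O)=O (supplies the oxygen atoms of diol 13, one of which remains as the aldehyde oxygen; it is regenerated by sodium periodate, [Na+].[O-]I(=O)(=O)=O)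
Why: Lemieux–Johnson cleavage of the only alkene; the ring 1,2-diol unit is protected as its benzyl-type ether and is not cleaved, and the buffered, near-neutral medium leaves the new α-stereocentre C3 untouched.

Step 8
Reactants: 14 methyl 2-[(1S,2R,4S)-4-formyl-2-hydroxy-2-{[(4-methoxyphenyl)methoxy]methyl}cyclopentyl]acetate
Product: 15 methyl 2-[(1S,2R,4S)-4-ethynyl-2-hydroxy-2-{[(4-methoxyphenyl)methoxy]methyl}cyclopentyl]acetate
Conditions: dimethyl (1-diazo-2-oxopropyl)phosphonate (1.5 equiv), K2CO3 (2 equiv), MeOH, 0 °C → rt
Reagents that add atoms: dimethyl (1-diazo-2-oxopropyl)phosphonate, CC(=O)C(=[N+]=[N-])P(=O)(OC)OC (its diazo carbon becomes the terminal alkyne carbon)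
Why: Ohira–Bestmann variant of the Seyferth–Gilbert homologation; methoxide removes the acetyl group of the reagent, the phosphonate anion olefinates the aldehyde, and loss of N2 with a 1,2-hydrogen shift gives the alkyne. Methanolysis of the methyl ester is degenerate, and carbonate at 0 °C keeps C3 from epimerising.

Step 9
Reactants: 15 methyl 2-[(1S,2R,4S)-4-ethynyl-2-hydroxy-2-{[(4-methoxyphenyl)methoxy]methyl}cyclopentyl]acetate; 16 1-bromo-3-methylbut-2-ene
Product: 18 methyl 2-[(1S,2R,4S)-2-hydroxy-2-{[(4-methoxyphenyl)methoxy]methyl}-4-[(2E)-6-methylhepta-2,5-dien-2-yl]cyclopentyl]acetate, via (E)-alkenyl(dimethyl)alane 17 (not isolated)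
Conditions: AlMe3 (3.5 equiv), Zr(C5H5)2Cl2 (0.2 equiv), H2O (1.5 equiv), CH2Cl2, −20 °C; then 16 (1.5 equiv), Pd(PPh3)4 (5 mol%), THF, 0 °C → rt; aq. potassium sodium tartrate
Reagents that add atoms: trimethylaluminium, C[Al](C)C (the methyl group on Ca)
Why: Negishi zirconium-catalysed carboalumination adds methyl and aluminium syn across the alkyne with aluminium on the terminal carbon, which fixes the (E)-geometry; the palladium-catalysed coupling of the alkenylalane with the prenyl halide occurs at the unsubstituted allyl terminus with retention and gives the 1,4-diene. The tertiary hydroxyl is carried as its aluminium alkoxide, and the water-accelerated low-temperature protocol spares the methyl ester.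

Step 10
Reactants: 18 methyl 2-[(1S,2R,4S)-2-hydroxy-2-{[(4-methoxyphenyl)methoxy]methyl}-4-[(2E)-6-methylhepta-2,5-dien-2-yl]cyclopentyl]acetate
Product: 19 2-[(1S,2R,4S)-2-hydroxy-2-{[(4-methoxyphenyl)methoxy]methyl}-4-[(2E)-6-methylhepta-2,5-dien-2-yl]cyclopentyl]acetic acid
Conditions: LiOH·H2O (3 equiv), THF/MeOH/H2O (3:1:1), rt; then 1 M HCl to pH 3 at 0 °C
Reagents that add atoms: lithium hydroxide, [Li+].[OH-] (its oxygen becomes the acid hydroxyl)
Why: Ester saponification; the trans tertiary hydroxyl cannot form a lactone and the primary oxygen is still protected.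

Step 11
Reactants: 20 rac-(3E)-pent-3-en-2-ol
Product: 21 (2S,3E)-pent-3-en-2-ol
Conditions: immobilised Candida antarctica lipase B, vinyl acetate (0.7 equiv), pentane, rt, to about 55% conversion; separation from the acetate
Reagents that add atoms: none
Why: Lipase-catalysed kinetic resolution by transesterification; the (R)-alcohol is acylated faster (Kazlauskas rule), so the unreacted alcohol is the (S)-enantiomer, and running past half conversion raises its purity.

Step 12
Reactants: 19 2-[(1S,2R,4S)-2-hydroxy-2-{[(4-methoxyphenyl)methoxy]methyl}-4-[(2E)-6-methylhepta-2,5-dien-2-yl]cyclopentyl]acetic acid; 21 (2S,3E)-pent-3-en-2-ol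
Product: 22 (2S,3E)-pent-3-en-2-yl 2-[(1S,2R,4S)-2-hydroxy-2-{[(4-methoxyphenyl)methoxy]methyl}-4-[(2E)-6-methylhepta-2,5-dien-2-yl]cyclopentyl]acetate
Conditions: EDC·HCl (1.5 equiv), DMAP (0.2 equiv), CH2Cl2, 0 °C → rt
Reagents that add atoms: none
Why: Steglich esterification through the acylpyridinium ion; the O–H of 21 is acylated with retention at the carbinol carbon, and the hindered tertiary hydroxyl does not compete.

Step 13
Reactants: 22 (2S,3E)-pent-3-en-2-yl 2-[(1S,2R,4S)-2-hydroxy-2-{[(4-methoxyphenyl)methoxy]methyl}-4-[(2E)-6-methylhepta-2,5-dien-2-yl]cyclopentyl]acetate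
Product: 25 (2S,3R,4E)-2-[(1S,2R,4S)-2-hydroxy-2-{[(4-methoxyphenyl)methoxy]methyl}-4-[(2E)-6-methylhepta-2,5-dien-2-yl]cyclopentyl]-3-methylhex-4-enoic acid, via (E)-silyl ketene acetal 23 (not isolated), via trimethylsilyl ester 24 (not isolated)
Conditions: LiN(iPr)2 (2.5 equiv), THF, −78 °C; Me3SiCl/Et3N (4 equiv), −78 °C → rt, then 50 °C; 1 M HCl work-up
Reagents that add atoms: none
Why: Ireland–Claisen rearrangement; kinetic deprotonation in THF gives the enolate with ring A trans to O–Li, silylation gives the (E)-ketene acetal (the tertiary alkoxide is silylated as well), and the chair with the carbinol methyl equatorial transfers the (S)-centre of 21 to C5' (R) while the axial ring A substituent fixes C1' (S), the erythro pair that becomes cis on ring B. In the rotamer of lowest A(1,3) strain the quaternary C1 covers the enolate face that the chair does not use, so substrate bias and chirality transfer reinforce each other. Acid work-up cleaves the silyl ester and the silyl ether.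

Step 14
Reactants: 25 (2S,3R,4E)-2-[(1S,2R,4S)-2-hydroxy-2-{[(4-methoxyphenyl)methoxy]methyl}-4-[(2E)-6-methylhepta-2,5-dien-2-yl]cyclopentyl]-3-methylhex-4-enoic acid
Product: 26 (2S,3R,4E)-2-[(1S,2R,4S)-2-hydroxy-2-{[(4-methoxyphenyl)methoxy]methyl}-4-[(2E)-6-methylhepta-2,5-dien-2-yl]cyclopentyl]-N-methoxy-N,3-dimethylhex-4-enamide
Conditions: MeNH(OMe)·HCl (2 equiv), EDC·HCl (1.5 equiv), HOBt (1.5 equiv), iPr2NEt (3 equiv), CH2Cl2, 0 °C → rt
Reagents that add atoms: N,O-dimethylhydroxylamine hydrochloride, CNOC.Cl
Why: Carbodiimide amidation through the benzotriazolyl ester; the α-centre C1' has no acylamino group, so the azlactone pathway of epimerisation is absent.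

Step 15
Reactants: 26 (2S,3R,4E)-2-[(1S,2R,4S)-2-hydroxy-2-{[(4-methoxyphenyl)methoxy]methyl}-4-[(2E)-6-methylhepta-2,5-dien-2-yl]cyclopentyl]-N-methoxy-N,3-dimethylhex-4-enamide
Product: 27 (4S,5R,6E)-4-[(1S,2R,4S)-2-hydroxy-2-{[(4-methoxyphenyl)methoxy]methyl}-4-[(2E)-6-methylhepta-2,5-dien-2-yl]cyclopentyl]-5-methylocta-1,6-dien-3-one
Conditions: CH2=CHMgBr (3.5 equiv), THF, −20 → 0 °C; inverse quench into cold 1 M HCl/Et2O
Reagents that add atoms: vinylmagnesium bromide, C=C[Mg]Br
Why: Weinreb ketone synthesis; the five-membered magnesium chelate holds the tetrahedral intermediate until the quench, so only one vinyl group adds (one equivalent is spent on the hydroxyl). The acidic inverse quench prevents conjugate addition of the released amine to the vinyl ketone and enolisation at C1'.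

Step 16
Reactants: 27 (4S,5R,6E)-4-[(1S,2R,4S)-2-hydroxy-2-{[(4-methoxyphenyl)methoxy]methyl}-4-[(2E)-6-methylhepta-2,5-dien-2-yl]cyclopentyl]-5-methylocta-1,6-dien-3-one
Product: 28 (4R,5S)-5-[(1S,2R,4S)-2-hydroxy-2-{[(4-methoxyphenyl)methoxy]methyl}-4-[(2E)-6-methylhepta-2,5-dien-2-yl]cyclopentyl]-4-methylcyclopent-2-en-1-one
Conditions: second-generation Hoveyda–Grubbs catalyst RuCl2(H2IMes)(=CH-C6H4-2-OiPr) (5 mol%), CH2Cl2 (5 mM), 40 °C
Reagents that add atoms: none
Why: Ring-closing metathesis; the catalyst loads on the unhindered propenyl group and closes onto the vinyl ketone to the five-membered enone with loss of propene, while the two trisubstituted alkenes of the side chain are too hindered to take part. The neutral conditions keep the cis relation at C1'/C5'.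

Step 17
Reactants: 28 (4R,5S)-5-[(1S,2R,4S)-2-hydroxy-2-{[(4-methoxyphenyl)methoxy]methyl}-4-[(2E)-6-methylhepta-2,5-dien-2-yl]cyclopentyl]-4-methylcyclopent-2-en-1-one
Product: 29 (4R,5S)-5-[(1S,2R,4S)-2-hydroxy-2-(hydroxymethyl)-4-[(2E)-6-methylhepta-2,5-dien-2-yl]cyclopentyl]-4-methylcyclopent-2-en-1-one
Conditions: DDQ (1.3 equiv), CH2Cl2/pH 7 phosphate buffer (10:1), 0 °C
Reagents that add atoms: none
Why: Oxidative cleavage of a p-methoxybenzyl ether; hydride abstraction from the electron-rich benzylic position gives an oxocarbenium ion that water hydrolyses, under neutral conditions that do not enolise the ketone. Low temperature and short contact limit attack on the doubly allylic CH2.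

Step 18
Reactants: 29 (4R,5S)-5-[(1S,2R,4S)-2-hydroxy-2-(hydroxymethyl)-4-[(2E)-6-methylhepta-2,5-dien-2-yl]cyclopentyl]-4-methylcyclopent-2-en-1-one
Product: 30 [(1R,2S,4S)-1-hydroxy-4-[(2E)-6-methylhepta-2,5-dien-2-yl]-2-[(1S,5R)-5-methyl-2-oxocyclopent-3-en-1-yl]cyclopentyl]methyl acetate
Conditions: Ac2O (1.5 equiv), pyridine (3 equiv), CH2Cl2, 0 °C → rt
Reagents that add atoms: acetic anhydride, CC(=O)OC(C)=O
Why: Selective O-acetylation of the primary hydroxyl; the tertiary hydroxyl is not acylated without a nucleophilic catalyst, and pyridine is too weak a base to enolise the ketone at C1' in the time needed.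

Step 19
Reactants: 30 [(1R,2S,4S)-1-hydroxy-4-[(2E)-6-methylhepta-2,5-dien-2-yl]-2-[(1S,5R)-5-methyl-2-oxocyclopent-3-en-1-yl]cyclopentyl]methyl acetate
Product: 31 [(1R,2S,4S)-1-hydroxy-4-[(2E,4E)-6-hydroperoxy-6-methylhepta-2,4-dien-2-yl]-2-[(1S,5R)-5-methyl-2-oxocyclopent-3-en-1-yl]cyclopentyl]methyl acetate
Conditions: O2, 5,10,15,20-tetraphenylporphyrin (1 mol%), visible light, CH2Cl2, −20 °C; chromatographic separation of regioisomers
Reagents that add atoms: dioxygen (as singlet oxygen formed by sensitisation), O=O
Why: Schenck ene reaction; singlet oxygen bonds to Ce of the less hindered terminal alkene and takes a hydrogen from the doubly allylic Cc, which lies on the more substituted side of that alkene, so the double bond moves to Cc=Cd as the (E)-alkene in conjugation with Ca=Cb. The enone is inert to singlet oxygen; hydrogen abstraction from the (Z)-methyl and attack on the Ca=Cb alkene give isomeric hydroperoxides that have to be separated.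

## Compound list

1 | (4-methoxyphenyl)methanol | COc1ccc(CO)cc1 | starting material
2 | tributyl(iodomethyl)stannane | CCCC[Sn](CCCC)(CCCC)CI | starting material
3 | tributyl{[(4-methoxyphenyl)methoxy]methyl}stannane | CCCC[Sn](CCCC)(CCCC)COCc1ccc(OC)cc1 | intermediate
4 | 5,6-dihydro-2H-pyran-2-one | O=C1C=CCCO1 | starting material
5 | potassium ethenyltrifluoroborate | [K+].C=C[B-](F)(F)F | starting material
6 | (4S)-4-ethenyloxan-2-one | O=C1C[C@@H](C=C)CCO1 | intermediate
7 | [(4-methoxyphenyl)methoxy]methyllithium | [Li]COCc1ccc(OC)cc1 | intermediate (not isolated)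
8 | (4S)-4-ethenyl-6-hydroxy-1-[(4-methoxyphenyl)methoxy]hexan-2-one | COc1ccc(COCC(=O)C[C@@H](C=C)CCO)cc1 | intermediate
9 | (3S)-3-ethenyl-6-[(4-methoxyphenyl)methoxy]-5-oxohexanal | COc1ccc(COCC(=O)C[C@@H](C=C)CC=O)cc1 | intermediate
10 | methyl (triphenyl-λ5-phosphanylidene)acetate | COC(=O)C=P(c1ccccc1)(c1ccccc1)c1ccccc1 | starting material
11 | methyl (2E,5S)-5-ethenyl-8-[(4-methoxyphenyl)methoxy]-7-oxooct-2-enoate | COc1ccc(COCC(=O)C[C@@H](C=C)C/C=C/C(=O)OC)cc1 | intermediate
12 | methyl 2-[(1S,2R,4S)-4-ethenyl-2-hydroxy-2-{[(4-methoxyphenyl)methoxy]methyl}cyclopentyl]acetate | COc1ccc(COC[C@@]2(O)C[C@@H](C=C)C[C@H]2CC(=O)OC)cc1 | intermediate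
13 | methyl 2-[(1S,2R,4S)-4-(1,2-dihydroxyethyl)-2-hydroxy-2-{[(4-methoxyphenyl)methoxy]methyl}cyclopentyl]acetate (both carbinol epimers) | COc1ccc(COC[C@@]2(O)C[C@@H](C(O)CO)C[C@H]2CC(=O)OC)cc1 | intermediate (not isolated)
14 | methyl 2-[(1S,2R,4S)-4-formyl-2-hydroxy-2-{[(4-methoxyphenyl)methoxy]methyl}cyclopentyl]acetate | COc1ccc(COC[C@@]2(O)C[C@@H](C=O)C[C@H]2CC(=O)OC)cc1 | intermediate
15 | methyl 2-[(1S,2R,4S)-4-ethynyl-2-hydroxy-2-{[(4-methoxyphenyl)methoxy]methyl}cyclopentyl]acetate | COc1ccc(COC[C@@]2(O)C[C@@H](C#C)C[C@H]2CC(=O)OC)cc1 | intermediate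
16 | 1-bromo-3-methylbut-2-ene | CC(C)=CCBr | starting material
17 | (E)-alkenyl(dimethyl)alane of 15 after methyl addition, with the tertiary oxygen as its dimethylaluminium alkoxide | COc1ccc(COC[C@@]2(O[Al](C)C)C[C@@H](/C(C)=C/[Al](C)C)C[C@H]2CC(=O)OC)cc1 | intermediate (not isolated)
18 | methyl 2-[(1S,2R,4S)-2-hydroxy-2-{[(4-methoxyphenyl)methoxy]methyl}-4-[(2E)-6-methylhepta-2,5-dien-2-yl]cyclopentyl]acetate | COc1ccc(COC[C@@]2(O)C[C@@H](/C(C)=C/CC=C(C)C)C[C@H]2CC(=O)OC)cc1 | intermediate
19 | 2-[(1S,2R,4S)-2-hydroxy-2-{[(4-methoxyphenyl)methoxy]methyl}-4-[(2E)-6-methylhepta-2,5-dien-2-yl]cyclopentyl]acetic acid | COc1ccc(COC[C@@]2(O)C[C@@H](/C(C)=C/CC=C(C)C)C[C@H]2CC(=O)O)cc1 | intermediate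
20 | rac-(3E)-pent-3-en-2-ol | C/C=C/C(C)O | starting material
21 | (2S,3E)-pent-3-en-2-ol | C/C=C/[C@H](C)O | intermediate
22 | (2S,3E)-pent-3-en-2-yl 2-[(1S,2R,4S)-2-hydroxy-2-{[(4-methoxyphenyl)methoxy]methyl}-4-[(2E)-6-methylhepta-2,5-dien-2-yl]cyclopentyl]acetate | COc1ccc(COC[C@@]2(O)C[C@@H](/C(C)=C/CC=C(C)C)C[C@H]2CC(=O)O[C@@H](C)/C=C/C)cc1 | intermediate
23 | (E)-trimethylsilyl ketene acetal of 22, tertiary hydroxyl as trimethylsilyl ether | COc1ccc(COC[C@@]2(O[Si](C)(C)C)C[C@@H](/C(C)=C/CC=C(C)C)C[C@H]2/C=C(/O[Si](C)(C)C)O[C@@H](C)/C=C/C)cc1 | intermediate (not isolated)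
24 | trimethylsilyl ester of 25, tertiary hydroxyl as trimethylsilyl ether | COc1ccc(COC[C@@]2(O[Si](C)(C)C)C[C@@H](/C(C)=C/CC=C(C)C)C[C@H]2[C@@H](C(=O)O[Si](C)(C)C)[C@H](C)/C=C/C)cc1 | intermediate (not isolated)
25 | (2S,3R,4E)-2-[(1S,2R,4S)-2-hydroxy-2-{[(4-methoxyphenyl)methoxy]methyl}-4-[(2E)-6-methylhepta-2,5-dien-2-yl]cyclopentyl]-3-methylhex-4-enoic acid | COc1ccc(COC[C@@]2(O)C[C@@H](/C(C)=C/CC=C(C)C)C[C@H]2[C@@H](C(=O)O)[C@H](C)/C=C/C)cc1 | intermediate
26 | (2S,3R,4E)-2-[(1S,2R,4S)-2-hydroxy-2-{[(4-methoxyphenyl)methoxy]methyl}-4-[(2E)-6-methylhepta-2,5-dien-2-yl]cyclopentyl]-N-methoxy-N,3-dimethylhex-4-enamide | COc1ccc(COC[C@@]2(O)C[C@@H](/C(C)=C/CC=C(C)C)C[C@H]2[C@@H](C(=O)N(C)OC)[C@H](C)/C=C/C)cc1 | intermediate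
27 | (4S,5R,6E)-4-[(1S,2R,4S)-2-hydroxy-2-{[(4-methoxyphenyl)methoxy]methyl}-4-[(2E)-6-methylhepta-2,5-dien-2-yl]cyclopentyl]-5-methylocta-1,6-dien-3-one | COc1ccc(COC[C@@]2(O)C[C@@H](/C(C)=C/CC=C(C)C)C[C@H]2[C@@H](C(=O)C=C)[C@H](C)/C=C/C)cc1 | intermediate
28 | (4R,5S)-5-[(1S,2R,4S)-2-hydroxy-2-{[(4-methoxyphenyl)methoxy]methyl}-4-[(2E)-6-methylhepta-2,5-dien-2-yl]cyclopentyl]-4-methylcyclopent-2-en-1-one | COc1ccc(COC[C@@]2(O)C[C@@H](/C(C)=C/CC=C(C)C)C[C@H]2[C@H]3C(=O)C=C[C@H]3C)cc1 | intermediate
29 | (4R,5S)-5-[(1S,2R,4S)-2-hydroxy-2-(hydroxymethyl)-4-[(2E)-6-methylhepta-2,5-dien-2-yl]cyclopentyl]-4-methylcyclopent-2-en-1-one | OC[C@@]1(O)C[C@@H](/C(C)=C/CC=C(C)C)C[C@H]1[C@H]2C(=O)C=C[C@H]2C | intermediate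
30 | [(1R,2S,4S)-1-hydroxy-4-[(2E)-6-methylhepta-2,5-dien-2-yl]-2-[(1S,5R)-5-methyl-2-oxocyclopent-3-en-1-yl]cyclopentyl]methyl acetate | CC(=O)OC[C@@]1(O)C[C@@H](/C(C)=C/CC=C(C)C)C[C@H]1[C@H]2C(=O)C=C[C@H]2C | intermediate
31 | [(1R,2S,4S)-1-hydroxy-4-[(2E,4E)-6-hydroperoxy-6-methylhepta-2,4-dien-2-yl]-2-[(1S,5R)-5-methyl-2-oxocyclopent-3-en-1-yl]cyclopentyl]methyl acetate | CC(=O)OC[C@@]1(O)C[C@@H](/C(C)=C/C=C/C(C)(C)OO)C[C@H]1[C@H]1C(=O)C=C[C@H]1C | target

## Step count and least certain steps

Total: 19 steps. Longest linear sequence: 17 steps (steps 2–10 and 12–19; steps 1 and 11 are side branches of one step each).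

**Step 6 (key step).** Two things are most likely to go wrong. The first is over-reduction: a second electron reaches the ketyl before it cyclises, and the p-methoxybenzyloxy group is expelled or the ketone is simply reduced. The second is incomplete discrimination between the chair and a boat-like transition state, which lowers the cis ratio of C3 to C5. Fallback: a tin hydride radical chain replaces the two-electron reductant. It sets out from 11 and comes back at 12: Bu3SnH (1.5 equiv), AIBN (0.1 equiv), benzene (10 mM), 80 °C, then hydrolytic work-up. The O-stannyl ketyl adds 5-exo to the enoate and the α-ester radical is quenched by hydrogen-atom transfer. No carbanion is formed at any point, so the α-oxygen cannot be lost by elimination. No new compound is made on the way.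

**Step 19.** The ene reaction is likely to lack regiocontrol: hydrogen abstraction from the (Z)-methyl of the terminal alkene and attack on the Ca=Cb alkene compete, so 31 is expected as one of several isomeric hydroperoxides. Fallback: a radical-chain autoxidation that selects by C–H bond strength instead of by alkene geometry. It sets out from 30 and comes back at 31: O2 (1 atm), N-hydroxyphthalimide (10 mol%), MeCN, 35 °C, stopped at low conversion with recycling of 30. The phthalimide-N-oxyl radical abstracts the doubly allylic hydrogen on Cc, the pentadienyl radical takes up O2 at a tertiary terminus, and the peroxyl radical is reduced by the hydroxylamine. Only the two terminal positions Ca and Ce can then carry the hydroperoxide. No new compound is made on the way.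

**Step 13.** The likely failure is loss of enolate geometry, caused by aggregation with the neighbouring lithium alkoxide, which would erode the configuration at C1'. C5' stays secure because it depends only on the carbinol centre and the alkene geometry. The rearrangement may also be slow through a congested chair. Fallback: C1' is set after ring closure by kinetic protonation instead of by the pericyclic step. It sets out from 22 and comes back at 28.

- The rearrangement mixture of 25 and its C1' epimer, (2R,3R,4E)-acid F1, is carried through steps 14–16. This gives the epimeric amide F2, the epimeric dienone F3 and the trans-enone F4 beside 26, 27 and 28.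
- The enone mixture is treated with LiN(iPr)2 (2.2 equiv) in THF at −78 °C. Both epimers give the same planar dilithium dienolate F5.
- F5 is quenched at −78 °C with 2,6-di-tert-butyl-4-methylphenol. The proton enters C1' from the face away from the C5' methyl, which places ring A cis to that methyl and returns 28.

The same operation would repair any erosion at C1' that arises in steps 14–16.

**Step 9.** Possible failures are methyl transfer from aluminium to the ester, protonolysis of the alkenylalane before the coupling, and allylic transposition in the coupling. Fallback: a copper-catalysed methylboration followed by a Suzuki coupling, which needs no Lewis-acidic aluminium. It sets out from 15 and comes back at 18.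

- 15 is treated with B2pin2, MeI, CuCl (10 mol%), Xantphos and NaOtBu in THF at rt. Syn borylcupration and methylation of the alkenylcopper give the (E)-alkenyl pinacol boronate F6.
- F6 is coupled with 16 using Pd(PPh3)4 and CsF in THF at 60 °C, which gives 18.

**Step 2.** Enantiofacial control may be insufficient, or turnover low, because a lactone is a weaker acceptor than an enone and can open hydrolytically. Fallback: desymmetrisation of a meso anhydride. It does not start from a numbered compound; it replaces 4 and 5 by commercial diethyl (2E)-pent-2-enedioate F7 and comes back at 6.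

- F7 with CH2=CHMgBr, CuI and Me3SiCl in THF at −78 °C gives diethyl 3-ethenylpentanedioate F8.
- NaOH in aqueous ethanol gives 3-ethenylpentanedioic acid F9.
- Ac2O at 80 °C gives 4-ethenyloxane-2,6-dione F10.
- Methanolysis in Et2O at −20 °C with a cinchona alkaloid catalyst of the (DHQD)2AQN type gives (3S)-3-ethenyl-5-methoxy-5-oxopentanoic acid F11. The pseudoenantiomeric catalyst is used if it is the one that delivers this enantiomer.
- BH3·SMe2 in THF at 0 °C reduces the acid arm selectively, and a trace of TsOH closes the hydroxy ester to 6.

## Further compounds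

F0 | step 6 | none | none
F0 | step 19 | none | none
F1 | step 13 | (2R,3R,4E)-2-[(1S,2R,4S)-2-hydroxy-2-{[(4-methoxyphenyl)methoxy]methyl}-4-[(2E)-6-methylhepta-2,5-dien-2-yl]cyclopentyl]-3-methylhex-4-enoic acid (C1' epimer of 25) | COc1ccc(COC[C@@]2(O)C[C@@H](/C(C)=C/CC=C(C)C)C[C@H]2[C@H](C(=O)O)[C@H](C)/C=C/C)cc1
F2 | step 13 | C1' epimer of amide 26 | COc1ccc(COC[C@@]2(O)C[C@@H](/C(C)=C/CC=C(C)C)C[C@H]2[C@H](C(=O)N(C)OC)[C@H](C)/C=C/C)cc1
F3 | step 13 | C1' epimer of dienone 27 | COc1ccc(COC[C@@]2(O)C[C@@H](/C(C)=C/CC=C(C)C)C[C@H]2[C@H](C(=O)C=C)[C@H](C)/C=C/C)cc1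
F4 | step 13 | (4R,5R)-5-[(1S,2R,4S)-2-hydroxy-2-{[(4-methoxyphenyl)methoxy]methyl}-4-[(2E)-6-methylhepta-2,5-dien-2-yl]cyclopentyl]-4-methylcyclopent-2-en-1-one (trans, C1' epimer of 28) | COc1ccc(COC[C@@]2(O)C[C@@H](/C(C)=C/CC=C(C)C)C[C@H]2[C@@H]3C(=O)C=C[C@H]3C)cc1
F5 | step 13 | dilithium salt of the cross-conjugated dienolate of 28 (tertiary alkoxide and C1'=C2' enolate) | [Li+].[Li+].COc1ccc(COC[C@@]2([O-])C[C@@H](/C(C)=C/CC=C(C)C)C[C@H]2C3=C([O-])C=C[C@H]3C)cc1
F6 | step 9 | methyl 2-[(1S,2R,4S)-2-hydroxy-2-{[(4-methoxyphenyl)methoxy]methyl}-4-[(1E)-1-(4,4,5,5-tetramethyl-1,3,2-dioxaborolan-2-yl)prop-1-en-2-yl]cyclopentyl]acetate | COc1ccc(COC[C@@]2(O)C[C@@H](/C(C)=C/B3OC(C)(C)C(C)(C)O3)C[C@H]2CC(=O)OC)cc1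
F7 | step 2 | diethyl (2E)-pent-2-enedioate | CCOC(=O)/C=C/CC(=O)OCC
F8 | step 2 | diethyl 3-ethenylpentanedioate | CCOC(=O)CC(C=C)CC(=O)OCC
F9 | step 2 | 3-ethenylpentanedioic acid | OC(=O)CC(C=C)CC(=O)O
F10 | step 2 | 4-ethenyloxane-2,6-dione | O=C1CC(C=C)CC(=O)O1
F11 | step 2 | (3S)-3-ethenyl-5-methoxy-5-oxopentanoic acid | COC(=O)C[C@@H](C=C)CC(=O)O
A1 | alternative 1 | cis-fused 4-(but-3-en-2-yl)-7a-hydroxy-6-[(2E)-6-methylhepta-2,5-dien-2-yl]hexahydrocyclopenta[c]pyran-3(1H)-one (stereochemistry as in the SMILES) | O=C1OC[C@@]2(O)C[C@@H](/C(C)=C/CC=C(C)C)C[C@H]2[C@@H]1[C@H](C)C=C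
A2 | alternative 2 | 4-tert-butyl 1-ethyl cyclopent-1-ene-1,4-dicarboxylate (single enantiomer as in the SMILES) | CCOC(=O)C1=CC[C@H](C(=O)OC(C)(C)C)C1
A3 | alternative 2 | ethyl buta-2,3-dienoate | CCOC(=O)C=C=C
A4 | alternative 2 | tert-butyl prop-2-enoate | C=CC(=O)OC(C)(C)C
A5 | alternative 3 | {4-[(1E)-1-iodoprop-1-en-2-yl]-2-(5-methyl-2-oxocyclopent-3-en-1-yl)-1-[(triethylsilyl)oxy]cyclopentyl}methyl acetate (stereochemistry as in the SMILES) | CC(=O)OC[C@@]1(O[Si](CC)(CC)CC)C[C@@H](/C(C)=C/I)C[C@H]1[C@H]1C(=O)C=C[C@H]1C
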